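**Assumptions.** The SMILES is read as a nitrile carbon plus twenty CH2 groups on C5 of 1H-pyrrole-2-carbaldehyde (C26H44N2O). The molecule has no stereocentre, so it is its own single stereoisomer and no stereocontrol is needed. Undec-10-enenitrile is taken as a stock commercial chemical. Compounds are numbered in the order they appear in the forward steps.

**Retrosynthetic overview**
1. Target ⇒ acetal hydrolysis and Paal–Knorr condensation with ammonia: the pyrrole is the only ring and is closed last, from a 1,4-diketone that carries the future CHO as a diethyl acetal.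
2. 1,4-Diketone ⇒ Stetter disconnection of the future C5–C4 bond: the aldehyde carbon of a C22 ω-cyano aldehyde, as a carbene-bound acyl anion, adds to the β-carbon of 1,1-diethoxybut-3-en-2-one.
3. C22 ω-cyano aldehyde ⇒ alcohol oxidation ⇒ C11 + C11 sp3–sp3 Suzuki coupling of undec-10-enenitrile (through its 9-BBN adduct) with 11-bromoundecan-1-ol.
4. Enone ⇒ ethyl diethoxyacetate + vinylmagnesium bromide.

**Route**

Step 1
Reactants: 1 undec-10-enenitrile; 2 11-bromoundecan-1-ol
Product: 4 22-hydroxydocosanenitrile, via B-(10-cyanodecyl)-9-BBN 3 (not isolated)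
Conditions: 1 (1.3 equiv), 9-BBN (0.5 M in THF, 1.25 equiv), 0 °C → rt, 4 h; then 2 (1.0 equiv), Pd(OAc)2 (4 mol%), PCy3 (8 mol%), K3PO4·H2O (1.3 equiv), THF, rt, 24 h
Reagents that add atoms: none
Why: 9-BBN hydroborates the terminal alkene anti-Markovnikov without touching the nitrile, and the primary alkyl-9-BBN then couples with the primary alkyl bromide in a Pd/PCy3 alkyl–alkyl Suzuki–Miyaura coupling, where the bulky electron-rich phosphine lets oxidative addition and transmetalation outrun β-hydride elimination; no stereocentre is formed.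

Step 2
Reactants: 4 22-hydroxydocosanenitrile
Product: 5 22-oxodocosanenitrile
Conditions: TEMPO (10 mol%), PhI(OAc)2 (1.1 equiv), CH2Cl2, 30 °C, 4 h
Reagents that add atoms: none
Why: TEMPO/oxoammonium oxidation of a primary alcohol stops cleanly at the aldehyde in the absence of water and leaves the nitrile untouched; no stereocentre is formed.

Step 3
Reactants: 6 ethyl 2,2-diethoxyacetate; 7 vinylmagnesium bromide
Product: 9 1,1-diethoxybut-3-en-2-one, via magnesium hemiketal 8 (not isolated)
Conditions: 7 (1.0 M in THF, 1.05 equiv), THF, −78 °C, 1 h; inverse quench into AcOH (1.2 equiv)/THF at −78 °C; distil under reduced pressure over hydroquinone, use within a day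
Reagents that add atoms: none
Why: Nucleophilic acyl substitution by a Grignard reagent (ester-to-ketone mono-addition), in which chelation of magnesium by the α-ethoxy groups keeps the tetrahedral adduct 8 intact at −78 °C, so the ketone is released only in the acidic quench, away from remaining Grignard reagent; 9 has no stereocentre.

Step 4
Reactants: 5 22-oxodocosanenitrile; 9 1,1-diethoxybut-3-en-2-one
Product: 12 21-(5-formyl-1H-pyrrol-2-yl)henicosanenitrile, via diketo acetal 10 (not isolated), via pyrrole diethyl acetal 11 (not isolated)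
Conditions: 9 (1.3 equiv), 3-benzyl-5-(2-hydroxyethyl)-4-methylthiazolium chloride (20 mol%), Et3N (0.5 equiv), EtOH, 75 °C, 12 h; then NH4OAc (10 equiv), AcOH, 80 °C, 2 h; then 1 M HCl, THF, rt, 30 min
Reagents that add atoms: ammonium acetate, CC(=O)[O-].[NH4+]; water, O
Why: Stetter reaction, in which the thiazol-2-ylidene turns the aldehyde carbon of 5 into a nucleophilic Breslow intermediate that adds 1,4 to the electron-poor enone 9 and so joins two carbons that are both electrophilic, after which ammonia closes the 1,4-diketone by Paal–Knorr condensation and the pyrrol-2-yl acetal is hydrolysed through its azafulvenium ion to the aldehyde; no stereocentre is formed.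

**Compound list**

1 | undec-10-enenitrile | C=CCCCCCCCCC#N | starting material
2 | 11-bromoundecan-1-ol | OCCCCCCCCCCCBr | starting material
3 | 11-(9-borabicyclo[3.3.1]nonan-9-yl)undecanenitrile | N#CCCCCCCCCCCB1C2CCCC1CCC2 | intermediate
4 | 22-hydroxydocosanenitrile | N#CCCCCCCCCCCCCCCCCCCCCCO | intermediate
5 | 22-oxodocosanenitrile | N#CCCCCCCCCCCCCCCCCCCCCC=O | intermediate
6 | ethyl 2,2-diethoxyacetate | CCOC(=O)C(OCC)OCC | starting material
7 | vinylmagnesium bromide | C=C[Mg]Br | starting material
8 | bromomagnesium 1,1,2-triethoxybut-3-en-2-olate (racemic) | C=CC(OCC)(O[Mg]Br)C(OCC)OCC | intermediate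
9 | 1,1-diethoxybut-3-en-2-one | C=CC(=O)C(OCC)OCC | intermediate
10 | 26,26-diethoxy-22,25-dioxohexacosanenitrile | N#CCCCCCCCCCCCCCCCCCCCCC(=O)CCC(=O)C(OCC)OCC | intermediate
11 | 21-[5-(diethoxymethyl)-1H-pyrrol-2-yl]henicosanenitrile | N#CCCCCCCCCCCCCCCCCCCCCc1ccc(C(OCC)OCC)[nH]1 | intermediate
12 | 21-(5-formyl-1H-pyrrol-2-yl)henicosanenitrile | N#CCCCCCCCCCCCCCCCCCCCCc1ccc(C=O)[nH]1 | target

**Step count**

Total steps: 4. Longest linear sequence: 3 (steps 1, 2, 4); step 3 is a one-step side branch.

**Steps most likely to fail, with fallbacks**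

Step 4 is the riskiest: the carbene may divert 5 into acyloin, 9 may polymerise, and the pyrrolyl acetal may oligomerise before it is hydrolysed. The fallback keeps a reversed-polarity bond construction but moves it to the neighbouring bond, using an α-bromoketone as enolonium equivalent toward a β-keto ester enolate. It sets out from 5. SnCl2-catalysed insertion of ethyl diazoacetate into the aldehyde C–H bond (Roskamp homologation, CH2Cl2, rt) gives ethyl 23-cyano-3-oxotricosanoate F1. Its potassium enolate (K2CO3, acetone, rt) is C-alkylated with commercial 3-bromo-1,1-dimethoxypropan-2-one to give racemic ethyl 23-cyano-2-(3,3-dimethoxy-2-oxopropyl)-3-oxotricosanoate F2. Krapcho de-ethoxycarbonylation (LiCl, wet DMSO, 140 °C) leaves 26,26-dimethoxy-22,25-dioxohexacosanenitrile F3. NH4OAc/AcOH at 80 °C closes this to 21-[5-(dimethoxymethyl)-1H-pyrrol-2-yl]henicosanenitrile F4, which is hydrolysed in the same flask with 1 M HCl, and the fallback comes back to the route at 12.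

Step 1 is next: the free hydroxyl of 2 may interfere, and β-hydride elimination or protodeboronation may win over coupling. The fallback builds the C22 chain by olefin metathesis instead of sp3–sp3 cross-coupling. It sets out from 2 and 1. Copper-catalysed coupling of 2 with vinylmagnesium bromide 7 (2.2 equiv, the first equivalent spent on the hydroxyl; Li2CuCl4 cat., THF/NMP, 0 °C) gives tridec-12-en-1-ol F5. Cross-metathesis of F5 with an excess of 1 (Hoveyda–Grubbs II, CH2Cl2, 40 °C, ethene swept out) gives 22-hydroxydocos-10-enenitrile F6 as an E/Z mixture. Hydrogenation (H2 1 atm, Pd/C, EtOAc, rt) saturates the alkene without reducing the nitrile, and the fallback comes back to the route at 4.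

Step 3 is third: a second addition of 7, conjugate addition of ethoxide during the quench, or polymerisation of 9 on distillation may erode the yield. The fallback makes the enone by a homoenolate ring-opening instead of an acylation. It sets out from 6. Kulinkovich cyclopropanation (EtMgBr, Ti(OiPr)4 cat., THF, rt) gives 1-(diethoxymethyl)cyclopropan-1-ol F7, which can be stored. Pd(OAc)2 (10 mol%), pyridine and O2 (1 atm) in toluene at 80 °C open F7 to the palladium homoenolate, β-hydride elimination releases the enone, and the fallback comes back to the route at 9, prepared immediately before step 4.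

**Further compounds**

F1 | step 4 | ethyl 23-cyano-3-oxotricosanoate | N#CCCCCCCCCCCCCCCCCCCCCC(=O)CC(=O)OCC
F2 | step 4 | ethyl 23-cyano-2-(3,3-dimethoxy-2-oxopropyl)-3-oxotricosanoate (racemic) | N#CCCCCCCCCCCCCCCCCCCCCC(=O)C(CC(=O)C(OC)OC)C(=O)OCC
F3 | step 4 | 26,26-dimethoxy-22,25-dioxohexacosanenitrile | N#CCCCCCCCCCCCCCCCCCCCCC(=O)CCC(=O)C(OC)OC
F4 | step 4 | 21-[5-(dimethoxymethyl)-1H-pyrrol-2-yl]henicosanenitrile | N#CCCCCCCCCCCCCCCCCCCCCc1ccc(C(OC)OC)[nH]1
F5 | step 1 | tridec-12-en-1-ol | OCCCCCCCCCCCC=C
F6 | step 1 | 22-hydroxydocos-10-enenitrile (E/Z mixture) | N#CCCCCCCCCC=CCCCCCCCCCCCO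
F7 | step 3 | 1-(diethoxymethyl)cyclopropan-1-ol | OC1(CC1)C(OCC)OCC
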